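4 questions stood over this flask, and I expected one number to answer 3 of them.

    solid substrate ⇌ starting material, rate k1*(cs1 - [starting material]) while solid is left; crystals form when [starting material] > cs1 (cs1 = 0.090 M, k1 = 0.0039 /s)
    starting material + enzyme ⇌ complex (K2 = 98 /M, k2 = 1.6 × 10⁵ /M/s)
    complex ⇌ enzyme + target (K3 = 0.17 M, k3 = 65 /s)

solid substrate 0.18 M; enzyme 0.02 mol%; time 2.0 h

1. why nothing more happens at 2.0 h, or that something still does (for what has run out or reacted, a solid counts together with what of it has only dissolved) (no working catalyst is left / all of the solid substrate has reacted / forward and back rates have come level / it is still moving)
2. part of the solid substrate that has turned into other species by 2.0 h (what has only dissolved does not count)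
3. target at 2.0 h, in percent of the solid substrate charged
4. starting material at 2.0 h, in percent of the solid substrate charged

- solid substrate is a solid; its amount is given per volume of the solution
- at the start none of the solid substrate is in solution
- what has only dissolved of solid substrate counts as not reacted
- the reaction counts as stopped when no species that holds the solid substrate changes by six tenths of a point or more over the second half of the time
- starting material means what is dissolved; the solid is not counted in it
- run time (flask): 2.0 h

When both enzyme steps are level, c(target)/c(starting material) equals the product of their equilibrium constants, 98 /M times 0.17 M, which is 16.7. From this I took the left-over share, the part of the charge that stays as dissolved starting material once the steps are level, one part in one plus that product: 5.66%. That share of this charge is 0.0102 M, less than the solubility 0.090 M, so I expected no crystals to stand at the end.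

Next I asked whether the run gives time to get there. I replaced the climbing curve of c(starting material) by a constant and tried its two ends:

| c(starting material) held at | dissolving rate | time to dissolve the charge |
|---|---|---|
| none | 3.51 × 10⁻⁴ M/s | 0.142 h |
| 0.0102 M | 3.11 × 10⁻⁴ M/s | 0.161 h |

The rows differ by 12.8%, and that was the error I accepted, since a mean curve lies between them. The lower rate in the second row still stands below the enzyme's forward ceiling, 65 /s times the enzyme charged, which is 0.00234 M/s, so I took dissolving as the rate-limiting step while solid lasts. The longer time in the table is less than the run of 2.0 h, so I expected the steps to have come level. The enzyme is 0.02 mol% of the charge, so complex could hold hardly any of it. I therefore committed to level rates, 94.3% conversion and target, and 5.66% starting material.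

The forecast read forward and back rates have come level, with conversion 94.3%, target 94.3% and starting material 5.66%, holding that “the enzyme is fast enough to hold it there”.

This flask gave forward and back rates have come level, with conversion 94.3%, target 94.3% and starting material 5.66%, which is the left-over share of 5.66%. Half of its dissolving was done by 0.0749 h, between the 0.0710 h and 0.0805 h that half of the two table times give. The same flask read at 5.0 h held 94.3% target and 5.66% starting material, again the left-over share.

The rate constants stand for no real mixture; the run is a simulation.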